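All constants stand for no real mixture.

The constants below set two rivals for the substrate, the dissolved gas and the substrate itself, and the target, once made, meets the gas again.

substrate 0.0010 M; gas phase 0.054 mM (held); time 1.0 min

    dissolved gas + target → over-reacted product (k1 = 86 M⁻¹ s⁻¹)
    dissolved gas → decomposed reagent (k2 = 0.014 s⁻¹)
    gas phase ⇌ dissolved gas, rate k3*(csat - [dissolved gas]) (k3 = 0.47 s⁻¹, csat = 0.054 mM)
    2 substrate → self-condensation product (k4 = 71 M⁻¹ s⁻¹)
    substrate + dissolved gas → target (k5 = 3700 M⁻¹ s⁻¹)

1. how much target there is at 1.0 min, in percent of the substrate charged
2. the change that raises the amount of target at 1.0 min, in percent of the substrate charged most ("none" if none brings more than 2 percentage points) (Thursday's / Wednesday's / none)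
3. amount of target at 1.0 min, in percent of the substrate charged, after Thursday's

- Thursday's: doubling the saturation concentration of gas phase, all else as stated
- Wednesday's: doubling the transfer coefficient of step 3, all else as stated

- in percentages every species weighs as the substrate in it: one self-condensation product counts as two
- for a step with 2 of a species take k times the square, and two of it per event
- at the start none of the gas is dissolved
- run time (flask): 1.0 min

We begin by freezing the supply. At the charge, step 5 clears dissolved gas at 3.70 s⁻¹, faster than transfer refills it at 0.47 s⁻¹, so we take the gas as eaten on arrival and the target as made at a constant S = k3·csat = 0.0254 mM s⁻¹. Self-condensation starts at 0.142 mM s⁻¹, faster than S. The share reaching target is therefore S over the sum of S and the self-condensation rate: 15.2 % at the charge, 41.7 % at half the charge, and tending to one as substrate vanishes. Simpson's rule over these three gives 47.0 % of the charge made, taking tc = 18.5 s at rate S.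

Past tc we simply set the gas at csat, a rough freeze that ignores the substrate and the target still consuming it. Target then decays pseudo-first-order, and its lifetime under a saturated solution, τ = 1/(k1·csat) = 3.59 min, leaves 38.8 % at the reading. Either change doubles S, which lifts the amount made to 60.3 %, but Thursday's also halves τ. Thursday's gives 38.6 % and Wednesday's 48.2 %, so we choose Wednesday's.

The weak link is the supply, since gas already stands at 11.3 % of saturation at the charge and the gap shrinks as substrate falls. Putting S·k5[substrate]/(k3 + k5[substrate]) into the shares lowers the amount made to 43.2 % and this flask's target to 35.3 %.

The forecast gave 38 %, Wednesday's and 39.5 %, holding that “doubling the transfer coefficient speeds supply without raising that ceiling”.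

The flask holds 37.1 % of target at 1.0 min, with Wednesday's the better change at 5.9 percentage points against 1 point, and 38.1 % after Thursday's. Beside the target stands 6.23 % of over-reacted product. Carrying 37.1 % forward with τ gives 28.1 % at 2.00 min, and this flask reads 28.7 %.

For the neighbour left until 4.0 min, the same decay from 37.1 % gives 16.1 %. That flask holds 17.1 %.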